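**Retrosynthetic overview**
- The C-3 lactol configuration is set last: (R)-lactol ⇐ (R)-3-acetate ⇐ racemic lactol, by lipase dynamic kinetic acetylation and then enzymatic removal of the acetyl group at the acyl carbon.
- Key disconnection, aryl C-6–CH2: a hexasubstituted aryl bromide plus 1-[(E)-undec-1-enyl]cyclopropanol. The strained alcohol acts as a ketone homoenolate (nucleophilic β-carbon) in a palladium-catalysed ring-opening arylation that installs the whole enone side chain in one step.
- Aryl bromide ⇐ 3,5-dimethoxybenzaldehyde: ortho-carboxylation (closes the lactol–lactone ring), C-4 formylation, lactol masking with C-6 bromination; the O-methyl groups come off with BCl3 after the coupling.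
- Cyclopropanol ⇐ undec-1-yne + cyclopropanone ethyl hemiacetal, then trans-reduction of the alkyne.
- Ring order: the benzene ring is bought; the five-membered lactol–lactone ring is the only ring made (step 3); the cyclopropane is bought and consumed in the key step.

Assumption: the only stereocentre (C-3, R) is a lactol that racemises through its open formyl-acid form under base; I assume it holds its configuration in neutral, base-free aprotic media at or below room temperature, so it is set in the last two steps and the product is handled cold and base-free.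

**Step 1**
Reactants: 1 undec-1-yne; 2 1-ethoxycyclopropan-1-ol (cyclopropanone ethyl hemiacetal)
Product: 4 1-(undec-1-yn-1-yl)cyclopropan-1-ol, via undec-1-ynylmagnesium bromide 3 (not isolated)
Conditions: EtMgBr (1.1 equiv on 1, THF, 50 °C; 1.0 equiv on 2, THF, 0 °C); combine, 65 °C; then H2O
Reagents that add atoms: none
Why: The magnesium salt of the hemiacetal behaves as cyclopropanone towards the alkynyl Grignard reagent (Grignard 1,2-addition to a cyclopropanone equivalent), giving the tertiary cyclopropanol with no stereocentre.

**Step 2**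
Reactants: 4 1-(undec-1-yn-1-yl)cyclopropan-1-ol
Product: 5 1-[(1E)-undec-1-en-1-yl]cyclopropan-1-ol
Conditions: NaAlH2(OCH2CH2OCH3)2 (2 equiv), THF, 0 → 25 °C; aq. KNaC4H4O6
Reagents that add atoms: none
Why: Alkoxide-directed trans-hydroalumination of the propargylic alcohol followed by protonolysis gives only the (E)-allylic alcohol (propargylic alcohol trans-reduction), and the aluminium cyclopropoxide does not ring-open at this temperature.

**Step 3**
Reactants: 6 3,5-dimethoxybenzaldehyde
Product: 9 3-hydroxy-5,7-dimethoxy-2-benzofuran-1(3H)-one (racemic lactol), via lithium α-amino alkoxide 7 (not isolated), via ortho-lithiated α-amino alkoxide 8 (not isolated)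
Conditions: LiN(Me)CH2CH2NMe2 (1.1 equiv, from MeNHCH2CH2NMe2 + n-BuLi), THF, −20 °C; n-BuLi (3 equiv), −20 → 0 °C; CO2, −78 → 20 °C; 2 M HCl
Reagents that add atoms: carbon dioxide, O=C=O
Why: The chelating α-amino alkoxide and the 3-methoxy group together direct lithiation to C-2 (α-amino alkoxide-directed ortho-lithiation, Comins in situ protection); carboxylation and acid work-up free the aldehyde, which closes onto the new acid as the labile racemic lactol.

**Step 4**
Reactants: 9 3-hydroxy-5,7-dimethoxy-2-benzofuran-1(3H)-one
Product: 11 3-hydroxy-5,7-dimethoxy-1-oxo-1,3-dihydro-2-benzofuran-4-carbaldehyde (racemic), via aryl α-chloro ether 10 (not isolated)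
Conditions: Cl2CHOMe (3 equiv), TiCl4 (5 equiv), CH2Cl2, 0 → 25 °C; then ice/1 M HCl
Reagents that add atoms: dichloromethyl methyl ether, COC(Cl)Cl; water, O
Why: Rieche formylation goes to C-4, which is para to the 7-methoxy and ortho to the 5-methoxy group and is the usual site of electrophilic attack in 5,7-dimethoxyphthalides, whereas C-6 is crowded between two methoxy groups.

**Step 5**
Reactants: 11 3-hydroxy-5,7-dimethoxy-1-oxo-1,3-dihydro-2-benzofuran-4-carbaldehyde
Product: 13 6-bromo-3,5,7-trimethoxy-1-oxo-1,3-dihydro-2-benzofuran-4-carbaldehyde (racemic), via methyl pseudo-ester 12 (not isolated)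
Conditions: H2SO4 (0.2 equiv), MeOH, 65 °C; then NBS (1.1 equiv), 25 → 50 °C; cold 0.5 M HCl work-up
Reagents that add atoms: methanol, CO; N-bromosuccinimide, O=C1CCC(=O)N1Br
Why: Acid-catalysed pseudo-ester (methyl acetal) formation masks the lactol against oxidation and against ring-opening by base later, and electrophilic aromatic bromination can then only occur at the one free ring position, C-6, activated by two ortho methoxy groups.

**Step 6**
Reactants: 13 6-bromo-3,5,7-trimethoxy-1-oxo-1,3-dihydro-2-benzofuran-4-carbaldehyde; 5 1-[(1E)-undec-1-en-1-yl]cyclopropan-1-ol (1.5 equiv)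
Product: 14 3,5,7-trimethoxy-1-oxo-6-[(4E)-3-oxotetradec-4-en-1-yl]-1,3-dihydro-2-benzofuran-4-carbaldehyde (racemic at C-3)
Conditions: Pd(OAc)2 (5 mol %), XPhos (10 mol %), Cs2CO3 (2 equiv), toluene, 80 °C
Reagents that add atoms: none
Why: Proposed new method: zerovalent palladium inserts into the electron-poor C–Br bond, the cyclopropanol exchanges onto palladium as its alkoxide, strain-driven β-carbon elimination turns the future β-carbon of the enone into a palladium-bound homoenolate, and reductive elimination joins it to the aryl carbon. The bulky biaryl phosphine and the two ortho methoxy groups should favour reductive elimination over β-hydride loss, and the alkoxide pathway should outrun arylation of the hindered 1,2-disubstituted alkene. The closest known reaction type is the palladium-catalysed ring-opening cross-coupling of 1-alkyl and 1-aryl cyclopropanols (ketone homoenolates) with aryl bromides, here extended to a 1-alkenylcyclopropanol and a hexasubstituted aryl bromide.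

**Step 7**
Reactants: 14 3,5,7-trimethoxy-1-oxo-6-[(4E)-3-oxotetradec-4-en-1-yl]-1,3-dihydro-2-benzofuran-4-carbaldehyde
Product: 16 racemic 3,5,7-trihydroxy-1-oxo-6-[(4E)-3-oxotetradec-4-en-1-yl]-1,3-dihydro-2-benzofuran-4-carbaldehyde, via 3-chloro bis(dichloroborinate) 15 (not isolated)
Conditions: BCl3 (6 equiv), CH2Cl2, −78 → 20 °C; then H2O/THF, 0 °C
Reagents that add atoms: water, O
Why: BCl3 ether cleavage is chelation-assisted at both aryl methoxy groups (each ortho to a C=O) and converts the pseudo-ester methoxy into the 3-chloride, which hydrolyses on work-up to the racemic lactol; the enone survives at this temperature.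

**Step 8**
Reactants: 16 racemic 3,5,7-trihydroxy-1-oxo-6-[(4E)-3-oxotetradec-4-en-1-yl]-1,3-dihydro-2-benzofuran-4-carbaldehyde
Product: 17 (3R)-4-formyl-5,7-dihydroxy-1-oxo-6-[(4E)-3-oxotetradec-4-en-1-yl]-1,3-dihydro-2-benzofuran-3-yl acetate
Conditions: immobilised Burkholderia cepacia lipase, vinyl acetate (5 equiv), Et3N (0.1 equiv), MTBE, 30 °C
Reagents that add atoms: vinyl acetate, CC(=O)OC=C
Why: In this lipase-catalysed dynamic kinetic resolution of a cyclic hemiacetal, catalytic Et3N keeps the lactol enantiomers in equilibrium through the open formyl carboxylate while the enzyme acetylates only one, so all of 16 funnels into one configurationally stable acetate; the lipase that gives the (R)-acetate is chosen by a short screen (Candida antarctica lipase B is the alternative), because the sense of selectivity cannot be predicted for this substrate.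

**Step 9**
Reactants: 17 (3R)-4-formyl-5,7-dihydroxy-1-oxo-6-[(4E)-3-oxotetradec-4-en-1-yl]-1,3-dihydro-2-benzofuran-3-yl acetate
Product: 18 (3R)-3,5,7-trihydroxy-1-oxo-6-[(4E)-3-oxotetradec-4-en-1-yl]-1,3-dihydro-2-benzofuran-4-carbaldehyde (CNP0275642.1)
Conditions: the same immobilised lipase, n-BuOH (5 equiv), MTBE, 5 °C; filter, evaporate cold
Reagents that add atoms: none
Why: Lipase-catalysed alcoholysis breaks the acyl–oxygen bond only, so C-3 is untouched and the (R) configuration carries over; the enzyme that made the (R)-acetate accepts it in reverse, and the base-free aprotic medium releases the neutral lactol without passing through the open carboxylate.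

**Compound list**
1 | undec-1-yne | CCCCCCCCCC#C | starting material
2 | 1-ethoxycyclopropan-1-ol | CCOC1(O)CC1 | starting material
3 | undec-1-yn-1-ylmagnesium bromide | CCCCCCCCCC#C[Mg]Br | intermediate
4 | 1-(undec-1-yn-1-yl)cyclopropan-1-ol | CCCCCCCCCC#CC1(O)CC1 | intermediate
5 | 1-[(1E)-undec-1-en-1-yl]cyclopropan-1-ol | CCCCCCCCC/C=C/C1(O)CC1 | intermediate
6 | 3,5-dimethoxybenzaldehyde | COc1cc(OC)cc(C=O)c1 | starting material
7 | lithium (3,5-dimethoxyphenyl){[2-(dimethylamino)ethyl](methyl)amino}methanolate | COc1cc(OC)cc(C(O[Li])N(C)CCN(C)C)c1 | intermediate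
8 | lithium (2-lithio-3,5-dimethoxyphenyl){[2-(dimethylamino)ethyl](methyl)amino}methanolate | COc1cc(OC)c([Li])c(C(O[Li])N(C)CCN(C)C)c1 | intermediate
9 | 3-hydroxy-5,7-dimethoxy-2-benzofuran-1(3H)-one (racemic) | COc1cc(OC)c2c(c1)C(O)OC2=O | intermediate
10 | 4-[chloro(methoxy)methyl]-3-hydroxy-5,7-dimethoxy-2-benzofuran-1(3H)-one | COc1cc(OC)c2c(c1C(Cl)OC)C(O)OC2=O | intermediate
11 | 3-hydroxy-5,7-dimethoxy-1-oxo-1,3-dihydro-2-benzofuran-4-carbaldehyde (racemic) | COc1cc(OC)c2c(c1C=O)C(O)OC2=O | intermediate
12 | 3,5,7-trimethoxy-1-oxo-1,3-dihydro-2-benzofuran-4-carbaldehyde (racemic) | COc1cc(OC)c2c(c1C=O)C(OC)OC2=O | intermediate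
13 | 6-bromo-3,5,7-trimethoxy-1-oxo-1,3-dihydro-2-benzofuran-4-carbaldehyde (racemic) | COc1c(Br)c(OC)c2c(c1C=O)C(OC)OC2=O | intermediate
14 | 3,5,7-trimethoxy-1-oxo-6-[(4E)-3-oxotetradec-4-en-1-yl]-1,3-dihydro-2-benzofuran-4-carbaldehyde (racemic) | CCCCCCCCC/C=C/C(=O)CCc1c(OC)c(C=O)c2c(c1OC)C(=O)OC2OC | intermediate
15 | 3-chloro-4-formyl-1-oxo-6-[(4E)-3-oxotetradec-4-en-1-yl]-1,3-dihydro-2-benzofuran-5,7-diyl bis(dichloroborinate) | CCCCCCCCC/C=C/C(=O)CCc1c(OB(Cl)Cl)c(C=O)c2c(c1OB(Cl)Cl)C(=O)OC2Cl | intermediate
16 | racemic 3,5,7-trihydroxy-1-oxo-6-[(4E)-3-oxotetradec-4-en-1-yl]-1,3-dihydro-2-benzofuran-4-carbaldehyde | CCCCCCCCC/C=C/C(=O)CCc1c(O)c(C=O)c2c(c1O)C(=O)OC2O | intermediate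
17 | (3R)-4-formyl-5,7-dihydroxy-1-oxo-6-[(4E)-3-oxotetradec-4-en-1-yl]-1,3-dihydro-2-benzofuran-3-yl acetate | CCCCCCCCC/C=C/C(=O)CCc1c(O)c(C=O)c2c(c1O)C(=O)O[C@H]2OC(C)=O | intermediate
18 | (3R)-3,5,7-trihydroxy-1-oxo-6-[(4E)-3-oxotetradec-4-en-1-yl]-1,3-dihydro-2-benzofuran-4-carbaldehyde | CCCCCCCCC/C=C/C(=O)CCc1c(O)c(C=O)c2c(c1O)C(=O)O[C@H]2O | target

**Step count and risks**
Total: 9 steps. Longest linear sequence: 7 steps (6 → 18, steps 3 to 9); the cyclopropanol branch is 2 steps.

Most likely to fail, first: step 6. The alkenyl group could divert the arylpalladium species into arylation or ring expansion of the alkenylcyclopropanol, or the palladium homoenolate could lose a β-hydride to give a divinyl ketone and reduced arene. The fallback sets out from 13 and comes back at 14 and drops the strained ring altogether: commercial (2E)-dodec-2-enal and CH2=CHMgBr (THF, −78 °C) give (4E)-tetradeca-1,4-dien-3-ol F1 by 1,2-addition. A Heck arylation of the terminal vinyl group of F1 with 13 (Pd(OAc)2, n-Bu4NCl, NaHCO3, DMF, 70 °C) then ends with β-hydride elimination towards the carbinol, and the enol tautomerises to ketone 14 directly, with no alkoxide base and no cyclopropanol.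

Second: step 8. The lipase may reject the hindered lactol, show the wrong sense, or the lactol may equilibrate too slowly. The fallback sets out from 16 and comes back at 18, bypassing 17 and step 9: physical resolution of racemic 16 by preparative supercritical-fluid chromatography on an amylose tris(3,5-dimethylphenylcarbamate) phase (CO2/2-propanol with 0.1 % formic acid, 10 °C), collecting the (R)-enantiomer. The (S) fraction is re-equilibrated with catalytic Et3N and re-injected, so no new compound is made (entry F0).

Third: step 3. Lithiation could go instead to C-4, between the two methoxy groups. The fallback sets out from 6 and comes back at 9 and fixes the regiochemistry by electrophilic substitution: NBS in MeCN at 25 °C brominates ortho to the formyl group and para to a methoxy group, giving 2-bromo-3,5-dimethoxybenzaldehyde F2. Palladium-catalysed hydroxycarbonylation (Pd(OAc)2, 4,5-bis(diphenylphosphino)-9,9-dimethylxanthene, CO 1 atm, K2CO3, H2O/dioxane, 90 °C; then HCl) converts C–Br into CO2H, which closes onto the aldehyde as lactol 9.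

**Further compounds**
F1 | step 6 | (4E)-tetradeca-1,4-dien-3-ol | CCCCCCCCC/C=C/C(O)C=C
F0 | step 8 | none | none
F2 | step 3 | 2-bromo-3,5-dimethoxybenzaldehyde | COc1cc(OC)c(Br)c(C=O)c1
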